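(The constants were drawn at random within sensible limits, and the outcome is calculated.)

The pitfall in a stepwise ligand exchange is to reach for slow dosing to protect the first product from the next step, without asking whether the flask has time to spare.

| flask | starting complex | incoming ligand | time | remark |
|---|---|---|---|---|
| east | 10 mM | 10.5 mM (fed, over 1.0 h) | 80 min | all else is in the flask from the start; the feed brings no volume worth counting |
| south-west | 10 mM (in portions, 3, over 1.0 h) | 10.5 mM | 80 min | first portion at the start, last at 1.0 h |
| north-west | 10 mM | 10.5 mM | 80 min | everything together at the start |
| north | 10 mM (fed, over 1.0 h) | 10.5 mM | 80 min | all else is in the flask from the start; the feed brings no volume worth counting |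

    complex with one exchanged + incoming ligand ⇌ leaving ligand + complex with two exchanged (K1 = 16, k1 = 0.0088 L mol⁻¹ s⁻¹)
    leaving ligand → by-product carried off (k2 = 2.2 × 10⁻⁴ s⁻¹)
    starting complex + incoming ligand ⇌ leaving ligand + complex with one exchanged (K3 = 1.4, k3 = 0.018 L mol⁻¹ s⁻¹)
    complex with two exchanged + incoming ligand ⇌ leaving ligand + complex with three exchanged (K4 = 35, k4 = 0.038 L mol⁻¹ s⁻¹)

- the flask that comes out highest in amount of complex with one exchanged, in percent of the starting complex charged, or "all alike" when all lie within 1.5 percentage points (east / south-west / north-west / north / all alike)
- complex with one exchanged at the end, in percent of the starting complex charged, east
- complex with one exchanged at the end, in percent of the starting complex charged, south-west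
- complex with one exchanged at the end, in percent of the starting complex charged, north-west
- complex with one exchanged at the end, in percent of the starting complex charged, north

The second exchange has a smaller rate constant than the first, 0.0088 L mol⁻¹ s⁻¹ against 0.018 L mol⁻¹ s⁻¹, so we reckon on the first exchange and two times. The starting complex is the limiting reagent of that exchange, at 10 mM against 10.5 mM of incoming ligand. With charges this close, the exchange time is the time the forward step needs to use up about half of the starting complex:

exchange time = reciprocal of (0.018 L mol⁻¹ s⁻¹ × 10.5 mM) = 88.2 min

The second time is the contact time, the mean time a share of the dosed partner spends in the flask before the reading. A steady feed and equal portions both arrive on average 30.0 min after the start, so for east, north and south-west: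

contact time = 80 min − 30.0 min = 50.0 min

In north-west, everything is present from the start, so its contact time is 80 min. We estimate the share of starting complex used as contact time over contact time plus exchange time:

north-west: 47.6%
east, north, south-west: 36.2%

This estimate counts the forward step and leaves out the way back and the later exchanges. Its share is larger for north-west than for the three dosed flasks, so we pick north-west and set the three dosed flasks side by side.

The forecast also names north-west, giving complex with one exchanged as 36% there, 30.4% in east, 29.5% in north and 27.4% in south-west. It holds that “Both steady feeds delay the build-up”. Unlike our reckoning, it sets south-west apart from the two feeds.

The simulation gives complex with one exchanged as 36.8% in north-west, 30.4% in east, 29.6% in north and 28.4% in south-west, so north-west comes out highest. A reading of north-west at 50 min, equal to the contact time of east, shows 65.3% of starting complex and 30.8% of complex with one exchanged, while east at 80.0 min shows 65.9% and 30.4%. Another run of east, dosed over 6.00 min for a contact time of 77.0 min, ends with 36.4% of complex with one exchanged.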